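**Strategy**

Ring B of the target is a cyclohexene (C6=C7) carrying an exocyclic methylene on C8 next to C9. This is the imprint of a vinylallene (C5=C6–C7=C8=C12) that has added across a C9=C10 alkene, with C1–C4 of ring A as the connecting chain. A single auxiliary-directed intramolecular Diels–Alder reaction therefore forms C5–C10 and C8–C9, closes rings A and B, delivers the 6,8(12)-diene as such and sets C5, C9 and C10. Its substrate is an open-chain (E)-β-methyl enoyl (R)-4-benzyloxazolidinone tied through a C3 dioxolane and the C4 gem-dimethyl carbon to an (E)-dienylallene. Four further steps free C11, set the axial C3 alcohol and attach umbelliferone.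

Key step: step 10

**Remarks and assumptions**

- Drimane numbering is used for the skeleton: ring A is C1–C5 and C10, ring B is C5–C10, C11 is the oxymethylene carbon and C12 the methylene carbon.
- Stereochemical check: the target is (3S,5S,9R,10R). Addition to the Cα Re face of the chelated (R)-4-benzyl imide gives 9R,10R and the acyl-endo mode gives 5S, so 17 and 18 as drawn need no correction.
- Design around the fixed step: a hydride reagent cannot tell the two esters of 5 apart. The enoate is therefore saponified first and the hindered ester reduced as the carboxylate salt. The auxiliary then goes on early, and the vinylallene is made last by neutral, room-temperature chemistry, so 17 never sees heat, hot amine or strong base.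
- Assumption: about 2.5 equiv of Me2AlCl are needed in step 10, because the dioxolane oxygens also bind aluminium.

**Route**

Step 1
Reactants: 1 ethyl 2,2-dimethyl-3-oxobutanoate; 2 methyl (2E)-4-bromo-3-methylbut-2-enoate
Product: 4 1-ethyl 8-methyl (6E)-2,2,6-trimethyl-3-oxooct-6-enedioate, via lithium enolate 3 (not isolated)
Conditions: LDA (LiN(i-Pr)2, 1.05 equiv), THF, −78 °C; then 2, DMPU, −78 → −30 °C
Reagents that add atoms: none
Why: Ketone enolate alkylation: the carbon between the two carbonyl groups of 1 is quaternary and the ester has no α-hydrogen, so LDA can only form the methyl-ketone enolate 3, which displaces the primary allylic bromide of 2 by SN2 to form the C1–C2 bond, while the β,β-disubstituted enoate resists Michael addition and keeps its (E)-geometry.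

Step 2
Reactants: 4 1-ethyl 8-methyl (6E)-2,2,6-trimethyl-3-oxooct-6-enedioate
Product: 5 1-ethyl 8-methyl (6E)-3,3-ethylenedioxy-2,2,6-trimethyloct-6-enedioate
Conditions: TMSOCH2CH2OTMS (3 equiv), TMSOTf (10 mol%), CH2Cl2, −78 → 0 °C; pyridine quench
Reagents that add atoms: 1,2-bis(trimethylsilyloxy)ethane, C[Si](C)(C)OCCO[Si](C)(C)C
Why: Noyori ketalisation: catalytic TMSOTf transfers the glycol unit from its bis-silyl ether to the ketone, driven by formation of hexamethyldisiloxane, and works on hindered ketones at low temperature without transesterification or migration of the enoate double bond.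

Step 3
Reactants: 5 1-ethyl 8-methyl (6E)-3,3-ethylenedioxy-2,2,6-trimethyloct-6-enedioate
Product: 6 lithium (2E)-8-ethoxy-6,6-ethylenedioxy-3,7,7-trimethyl-8-oxooct-2-enoate
Conditions: LiOH·H2O (1.2 equiv), THF/MeOH/H2O, 45 °C; evaporate, toluene azeotrope
Reagents that add atoms: lithium hydroxide, [Li+].[OH-]
Why: Ester saponification: hydroxide attacks the exposed methyl enoate, whereas the ethyl ester between the quaternary C4 and the ketal carbon C3 is far too shielded to react, and isolating the lithium salt keeps acid away from the ketal and supplies the carboxylate needed for the next step.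

Step 4
Reactants: 6 lithium (2E)-8-ethoxy-6,6-ethylenedioxy-3,7,7-trimethyl-8-oxooct-2-enoate
Product: 7 (2E)-6,6-ethylenedioxy-8-hydroxy-3,7,7-trimethyloct-2-enoic acid
Conditions: LiBH4 (3 equiv), THF, 0 → 65 °C; then cold 1 M HCl to pH 4
Reagents that add atoms: none
Why: Chemoselective hydride reduction: LiBH4 reduces esters but not carboxylate salts, so only the neopentyl ester is taken to the primary C5 alcohol, lithium coordination to the neighbouring dioxolane oxygen helping hydride delivery, while the conjugated carboxylate and its alkene are left alone.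

Step 5
Reactants: 7 (2E)-6,6-ethylenedioxy-8-hydroxy-3,7,7-trimethyloct-2-enoic acid; 8 (4R)-4-benzyl-1,3-oxazolidin-2-one
Product: 10 (4R)-4-benzyl-3-[(2E)-6,6-ethylenedioxy-8-hydroxy-3,7,7-trimethyloct-2-enoyl]-1,3-oxazolidin-2-one, via mixed pivalic anhydride 9 (not isolated)
Conditions: t-BuCOCl (1.1 equiv), Et3N (2.5 equiv), THF, −20 °C; then LiCl (1.2 equiv), 8, −20 → 23 °C
Reagents that add atoms: none
Why: N-Acylation of the oxazolidinone through a mixed anhydride: pivaloyl chloride activates only the carboxylate to give 9, which LiCl/Et3N-activated 8 attacks at the less hindered carbonyl, and because neither strong base nor an acid chloride is involved the (E)-β-methyl enoyl unit does not deconjugate and the hindered neopentyl alcohol does not compete.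

Step 6
Reactants: 10 (4R)-4-benzyl-3-[(2E)-6,6-ethylenedioxy-8-hydroxy-3,7,7-trimethyloct-2-enoyl]-1,3-oxazolidin-2-one
Product: 11 (4R)-4-benzyl-3-[(2E)-6,6-ethylenedioxy-3,7,7-trimethyl-8-oxooct-2-enoyl]-1,3-oxazolidin-2-one
Conditions: Dess–Martin periodinane (1.3 equiv), CH2Cl2, 0 → 23 °C
Reagents that add atoms: none
Why: Dess–Martin oxidation converts the primary neopentyl alcohol into the non-enolisable C5 aldehyde under near-neutral conditions that leave the imide, the ketal and the enoyl alkene untouched.

Step 7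
Reactants: 11 (4R)-4-benzyl-3-[(2E)-6,6-ethylenedioxy-3,7,7-trimethyl-8-oxooct-2-enoyl]-1,3-oxazolidin-2-one
Product: 12 (4R)-4-benzyl-3-[(2E,8E)-6,6-ethylenedioxy-9-iodo-3,7,7-trimethylnona-2,8-dienoyl]-1,3-oxazolidin-2-one
Conditions: CrCl2 (8 equiv), CHI3 (3 equiv), THF/1,4-dioxane, 0 → 23 °C, dark
Reagents that add atoms: iodoform, IC(I)I
Why: Takai olefination: the geminal dichromium carbenoid formed from iodoform and CrCl2 adds only to the aldehyde and eliminates to the (E)-vinyl iodide (C5=C6), the bulky quaternary C4 reinforcing the (E) preference, while imide and ketal are inert to the divalent chromium reagent.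

Step 8
Reactants: 12 (4R)-4-benzyl-3-[(2E,8E)-6,6-ethylenedioxy-9-iodo-3,7,7-trimethylnona-2,8-dienoyl]-1,3-oxazolidin-2-one; 13 prop-2-yn-1-ol
Product: 14 (4R)-4-benzyl-3-[(2E,8E)-6,6-ethylenedioxy-12-hydroxy-3,7,7-trimethyldodeca-2,8-dien-10-ynoyl]-1,3-oxazolidin-2-one
Conditions: PdCl2(PPh3)2 (3 mol%), CuI (6 mol%), Et3N, THF, 23 °C
Reagents that add atoms: none
Why: Sonogashira coupling joins the (E)-vinyl iodide to the terminal alkyne at room temperature, retaining the alkene geometry and tolerating the free hydroxyl group, the ketal and the imide.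

Step 9
Reactants: 14 (4R)-4-benzyl-3-[(2E,8E)-6,6-ethylenedioxy-12-hydroxy-3,7,7-trimethyldodeca-2,8-dien-10-ynoyl]-1,3-oxazolidin-2-one
Product: 17 (4R)-4-benzyl-3-[(2E,8E)-6,6-ethylenedioxy-3,7,7-trimethyldodeca-2,8,10,11-tetraenoyl]-1,3-oxazolidin-2-one, via sulfonylhydrazine 15 (not isolated), via propargylic diazene 16 (not isolated)
Conditions: PPh3 (1.5 equiv), DEAD (1.5 equiv), THF, −15 °C; then 2-nitrobenzenesulfonohydrazide (1.5 equiv), −15 °C; then 23 °C
Reagents that add atoms: none
Why: Myers allene synthesis: Mitsunobu displacement of the primary propargylic hydroxyl by the sulfonylhydrazide gives 15, loss of 2-nitrobenzenesulfinic acid on warming gives diazene 16, and its retro-ene loss of N2 delivers hydrogen to C7 and turns the alkyne into the terminal allene under neutral conditions at or below room temperature, so the trienimide is not heated.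

Step 10
Reactants: 17 (4R)-4-benzyl-3-[(2E,8E)-6,6-ethylenedioxy-3,7,7-trimethyldodeca-2,8,10,11-tetraenoyl]-1,3-oxazolidin-2-one
Product: 18 (4R)-4-benzyl-3-{[(1R,4aS,8aR)-6,6-ethylenedioxy-5,5,8a-trimethyl-2-methylidene-1,2,4a,5,6,7,8,8a-octahydronaphthalen-1-yl]carbonyl}-1,3-oxazolidin-2-one
Conditions: Me2AlCl (2.5 equiv), CH2Cl2, −30 → 0 °C; aqueous potassium sodium tartrate work-up
Reagents that add atoms: none
Why: Excess Me2AlCl converts the imide into the cationic dimethylaluminium chelate bridging both carbonyl oxygens, which fixes the enoyl unit s-cis and lowers its LUMO, and the s-cis vinylallene C5=C6–C7=C8 then adds across C9=C10 in a concerted, asynchronous [4+2] cycloaddition that forms C8–C9 and C5–C10. The closest known reaction types are the Lewis-acid-promoted intramolecular Diels–Alder reaction of 2,8,10-trienimides bearing oxazolidinone auxiliaries and the Diels–Alder reaction of vinylallenes. Ring B (C5 to C10) closes as the cycloadduct ring itself, and ring A (C10, C1 to C5) closes at the same time through the four-carbon chain that links diene terminus C5 to dienophile carbon C10, as in a 1,7,9-decatriene cyclisation with a chair-like chain. C9 and C10 are set by the auxiliary, the diene adding to the face of the chelated enoyl group anti to the benzyl group (the Cα Re face), while the (E)-geometry of the dienophile is carried over so that the C10 methyl and C11 are cis; C5 is set by the acyl-endo transition state, which places H5 anti to the C10 methyl and so gives the trans ring fusion. The step needs π-facial and endo selectivity, which the rigid chelate, the (E)-geometry of both partners and the folding bias of the C3 ketal and C4 gem-dimethyl group should secure. The allene keeps its outer double bond as the C8=C12 methylene and the new ring alkene falls at C6=C7, so the target diene needs no later adjustment.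

Step 11
Reactants: 18 (4R)-4-benzyl-3-{[(1R,4aS,8aR)-6,6-ethylenedioxy-5,5,8a-trimethyl-2-methylidene-1,2,4a,5,6,7,8,8a-octahydronaphthalen-1-yl]carbonyl}-1,3-oxazolidin-2-one
Product: 19 [(1R,4aS,8aR)-6,6-ethylenedioxy-5,5,8a-trimethyl-2-methylidene-1,2,4a,5,6,7,8,8a-octahydronaphthalen-1-yl]methanol
Conditions: LiBH4 (2.5 equiv), MeOH (2.5 equiv), THF, 0 °C; then 1 M NaOH
Reagents that add atoms: none
Why: Reductive removal of the oxazolidinone auxiliary: the methoxyborohydride formed from LiBH4 and methanol attacks the exocyclic carbonyl and reduces it to the primary C11 alcohol, releasing 8 for recovery, under conditions too weakly basic to epimerise C9 or move the 6,8(12)-diene.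

Step 12
Reactants: 19 [(1R,4aS,8aR)-6,6-ethylenedioxy-5,5,8a-trimethyl-2-methylidene-1,2,4a,5,6,7,8,8a-octahydronaphthalen-1-yl]methanol
Product: 20 [(1R,4aS,8aR)-5,5,8a-trimethyl-2-methylidene-6-oxo-1,2,4a,5,6,7,8,8a-octahydronaphthalen-1-yl]methanol
Conditions: PPTS (0.2 equiv), acetone/H2O, 50 °C
Reagents that add atoms: water, O
Why: Acid-catalysed ketal hydrolysis: relief of the crowding between the dioxolane and the C4 gem-dimethyl group speeds the hydrolysis, so the weak acid PPTS in wet acetone suffices, and it is not acidic enough to protonate the exocyclic diene and shift it into the ring.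

Step 13
Reactants: 20 [(1R,4aS,8aR)-5,5,8a-trimethyl-2-methylidene-6-oxo-1,2,4a,5,6,7,8,8a-octahydronaphthalen-1-yl]methanol
Product: 21 [(1R,4aS,6S,8aR)-6-hydroxy-5,5,8a-trimethyl-2-methylidene-1,2,4a,5,6,7,8,8a-octahydronaphthalen-1-yl]methanol
Conditions: L-Selectride (LiBH(s-Bu)3, 2.5 equiv), THF, −78 °C; aqueous work-up
Reagents that add atoms: none
Why: Bulky-hydride reduction of a 4,4-dimethyl-3-ketone in a trans-decalin: the axial approach of LiBH(s-Bu)3 is blocked by the axial hydrogens on C1 and C5, so hydride arrives equatorially and the new C3 hydroxyl is axial, trans to the C10 methyl and cis to H5 (3S).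

Step 14
Reactants: 21 [(1R,4aS,6S,8aR)-6-hydroxy-5,5,8a-trimethyl-2-methylidene-1,2,4a,5,6,7,8,8a-octahydronaphthalen-1-yl]methanol; 22 umbelliferone (7-hydroxy-2H-chromen-2-one)
Product: 23 7-{[(1R,4aS,6S,8aR)-6-hydroxy-5,5,8a-trimethyl-2-methylidene-1,2,4a,5,6,7,8,8a-octahydronaphthalen-1-yl]methoxy}-2H-chromen-2-one
Conditions: PPh3 (1.5 equiv), DIAD (1.5 equiv), THF, 0 → 23 °C
Reagents that add atoms: none
Why: Mitsunobu etherification: the acidic 7-hydroxyl of umbelliferone protonates the betaine and its phenoxide displaces the activated primary C11 oxygen by SN2, while the axial C3 hydroxyl next to the gem-dimethyl carbon is too hindered to be activated, so no protecting group is needed and no stereocentre is touched.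

**Compound list**

1 | ethyl 2,2-dimethyl-3-oxobutanoate | CCOC(=O)C(C)(C)C(C)=O | starting material
2 | methyl (2E)-4-bromo-3-methylbut-2-enoate | COC(=O)/C=C(\C)CBr | starting material
3 | lithium enolate of 1, ethyl 3-(lithiooxy)-2,2-dimethylbut-3-enoate | CCOC(=O)C(C)(C)C(=C)O[Li] | intermediate
4 | 1-ethyl 8-methyl (6E)-2,2,6-trimethyl-3-oxooct-6-enedioate | CCOC(=O)C(C)(C)C(=O)CC/C(C)=C/C(=O)OC | intermediate
5 | 1-ethyl 8-methyl (6E)-3,3-ethylenedioxy-2,2,6-trimethyloct-6-enedioate | CCOC(=O)C(C)(C)C1(CC/C(C)=C/C(=O)OC)OCCO1 | intermediate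
6 | lithium (2E)-8-ethoxy-6,6-ethylenedioxy-3,7,7-trimethyl-8-oxooct-2-enoate | CCOC(=O)C(C)(C)C1(CC/C(C)=C/C(=O)[O-])OCCO1.[Li+] | intermediate
7 | (2E)-6,6-ethylenedioxy-8-hydroxy-3,7,7-trimethyloct-2-enoic acid | OCC(C)(C)C1(CC/C(C)=C/C(=O)O)OCCO1 | intermediate
8 | (4R)-4-benzyl-1,3-oxazolidin-2-one | O=C1N[C@H](Cc2ccccc2)CO1 | starting material
9 | (2E)-6,6-ethylenedioxy-8-hydroxy-3,7,7-trimethyloct-2-enoic pivalic anhydride | OCC(C)(C)C1(CC/C(C)=C/C(=O)OC(=O)C(C)(C)C)OCCO1 | intermediate
10 | (4R)-4-benzyl-3-[(2E)-6,6-ethylenedioxy-8-hydroxy-3,7,7-trimethyloct-2-enoyl]-1,3-oxazolidin-2-one | OCC(C)(C)C1(CC/C(C)=C/C(=O)N2[C@H](Cc3ccccc3)COC2=O)OCCO1 | intermediate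
11 | (4R)-4-benzyl-3-[(2E)-6,6-ethylenedioxy-3,7,7-trimethyl-8-oxooct-2-enoyl]-1,3-oxazolidin-2-one | O=CC(C)(C)C1(CC/C(C)=C/C(=O)N2[C@H](Cc3ccccc3)COC2=O)OCCO1 | intermediate
12 | (4R)-4-benzyl-3-[(2E,8E)-6,6-ethylenedioxy-9-iodo-3,7,7-trimethylnona-2,8-dienoyl]-1,3-oxazolidin-2-one | I/C=C/C(C)(C)C1(CC/C(C)=C/C(=O)N2[C@H](Cc3ccccc3)COC2=O)OCCO1 | intermediate
13 | prop-2-yn-1-ol | C#CCO | starting material
14 | (4R)-4-benzyl-3-[(2E,8E)-6,6-ethylenedioxy-12-hydroxy-3,7,7-trimethyldodeca-2,8-dien-10-ynoyl]-1,3-oxazolidin-2-one | OCC#C/C=C/C(C)(C)C1(CC/C(C)=C/C(=O)N2[C@H](Cc3ccccc3)COC2=O)OCCO1 | intermediate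
15 | (4R)-4-benzyl-3-[(2E,8E)-6,6-ethylenedioxy-3,7,7-trimethyl-12-{1-[(2-nitrophenyl)sulfonyl]hydrazin-1-yl}dodeca-2,8-dien-10-ynoyl]-1,3-oxazolidin-2-one | NN(CC#C/C=C/C(C)(C)C1(CC/C(C)=C/C(=O)N2[C@H](Cc3ccccc3)COC2=O)OCCO1)S(=O)(=O)c4ccccc4[N+](=O)[O-] | intermediate
16 | (4R)-4-benzyl-3-[(2E,8E)-12-diazenyl-6,6-ethylenedioxy-3,7,7-trimethyldodeca-2,8-dien-10-ynoyl]-1,3-oxazolidin-2-one | N=NCC#C/C=C/C(C)(C)C1(CC/C(C)=C/C(=O)N2[C@H](Cc3ccccc3)COC2=O)OCCO1 | intermediate
17 | (4R)-4-benzyl-3-[(2E,8E)-6,6-ethylenedioxy-3,7,7-trimethyldodeca-2,8,10,11-tetraenoyl]-1,3-oxazolidin-2-one | C=C=C/C=C/C(C)(C)C1(CC/C(C)=C/C(=O)N2[C@H](Cc3ccccc3)COC2=O)OCCO1 | intermediate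
18 | (4R)-4-benzyl-3-{[(1R,4aS,8aR)-6,6-ethylenedioxy-5,5,8a-trimethyl-2-methylidene-1,2,4a,5,6,7,8,8a-octahydronaphthalen-1-yl]carbonyl}-1,3-oxazolidin-2-one; trans-fused, drimane 5S,9R,10R | C=C1C=C[C@@H]2C(C)(C)C3(OCCO3)CC[C@@]2(C)[C@@H]1C(=O)N4[C@H](Cc5ccccc5)COC4=O | intermediate
19 | [(1R,4aS,8aR)-6,6-ethylenedioxy-5,5,8a-trimethyl-2-methylidene-1,2,4a,5,6,7,8,8a-octahydronaphthalen-1-yl]methanol | C=C1C=C[C@@H]2C(C)(C)C3(OCCO3)CC[C@@]2(C)[C@@H]1CO | intermediate
20 | [(1R,4aS,8aR)-5,5,8a-trimethyl-2-methylidene-6-oxo-1,2,4a,5,6,7,8,8a-octahydronaphthalen-1-yl]methanol | C=C1C=C[C@@H]2C(C)(C)C(=O)CC[C@@]2(C)[C@@H]1CO | intermediate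
21 | [(1R,4aS,6S,8aR)-6-hydroxy-5,5,8a-trimethyl-2-methylidene-1,2,4a,5,6,7,8,8a-octahydronaphthalen-1-yl]methanol; axial C3 hydroxyl | C=C1C=C[C@@H]2C(C)(C)[C@@H](O)CC[C@@]2(C)[C@@H]1CO | intermediate
22 | umbelliferone, 7-hydroxy-2H-chromen-2-one | O=c1ccc2ccc(O)cc2o1 | starting material
23 | 7-{[(1R,4aS,6S,8aR)-6-hydroxy-5,5,8a-trimethyl-2-methylidene-1,2,4a,5,6,7,8,8a-octahydronaphthalen-1-yl]methoxy}-2H-chromen-2-one | C=C1C=C[C@@H]2C(C)(C)[C@@H](O)CC[C@@]2(C)[C@@H]1COc1ccc2ccc(=O)oc2c1 | target

**Step count**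

Total: 14 steps. Longest linear sequence: 14 steps (1 → 23).

**Steps most likely to fail**

Step 10. The Lewis acid may ionise the dioxolane or oligomerise the vinylallene faster than the hindered, trisubstituted dienophile cyclises. Alternatively, aluminium held by the ketal oxygens may leave the imide incompletely chelated, so that facial selectivity erodes. The fallback sets out from 17 and comes back at 18. Compound 17 is heated without any Lewis acid (toluene, BHT, 110 °C, sealed vessel). The thermal cycloaddition should give the trans-fused adducts of both diene faces, namely 18 and its ring diastereomer (4R)-4-benzyl-3-{[(1S,4aR,8aS)-6,6-ethylenedioxy-5,5,8a-trimethyl-2-methylidene-1,2,4a,5,6,7,8,8a-octahydronaphthalen-1-yl]carbonyl}-1,3-oxazolidin-2-one F1. The auxiliary then serves as a covalent resolving handle, not as a directing group: the two adducts are diastereomers and are separated by chromatography or crystallisation, and 18 enters step 11.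

Step 1. Proton transfer to enolate 3 from product 4 or from the γ-position of bromoester 2 may lead to polyalkylation and base-induced loss of the bromide. The fallback sets out from 2 and comes back at 4, and makes the same keto diester by soft alkylation followed by acylation.

- Bromide 2 is substituted by the sodium salt of di-tert-butyl malonate (NaH, THF, 0 °C) to give 1,1-di-tert-butyl 4-methyl (3E)-3-methylbut-3-ene-1,1,4-tricarboxylate F2.
- Trifluoroacetic acid in CH2Cl2 removes both tert-butyl groups to give 2-[(2E)-4-methoxy-2-methyl-4-oxobut-2-en-1-yl]propanedioic acid F3.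
- Heating in toluene decarboxylates F3 to (4E)-6-methoxy-4-methyl-6-oxohex-4-enoic acid F4.
- Oxalyl chloride with catalytic DMF gives methyl (2E)-6-chloro-3-methyl-6-oxohex-2-enoate F5.
- F5 is added at −78 °C to the lithium enolate of ethyl 2-methylpropanoate F6 (from the ester and LDA in THF). This crossed Claisen acylation gives a product that cannot be deprotonated between its carbonyl groups, namely 4, which continues with step 2.

Step 11. Hydride may attack the ring carbonyl of the oxazolidinone (endocyclic cleavage), because the exocyclic carbonyl on C9 is shielded by the quaternary C10 and by C8. The fallback sets out from 18 and comes back at 19. The imide is hydrolysed with lithium hydroperoxide (LiOH, H2O2, THF/H2O, 0 °C), which attacks the exocyclic carbonyl even in hindered imides. This gives (1R,4aS,8aR)-6,6-ethylenedioxy-5,5,8a-trimethyl-2-methylidene-1,2,4a,5,6,7,8,8a-octahydronaphthalene-1-carboxylic acid F7 together with recovered 8. Reduction of F7 with LiAlH4 (THF, 0 °C) then gives 19.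

**Further compounds**

F1 | step 10 | (4R)-4-benzyl-3-{[(1S,4aR,8aS)-6,6-ethylenedioxy-5,5,8a-trimethyl-2-methylidene-1,2,4a,5,6,7,8,8a-octahydronaphthalen-1-yl]carbonyl}-1,3-oxazolidin-2-one | C=C1C=C[C@H]2C(C)(C)C3(OCCO3)CC[C@]2(C)[C@H]1C(=O)N4[C@H](Cc5ccccc5)COC4=O
F2 | step 1 | 1,1-di-tert-butyl 4-methyl (3E)-3-methylbut-3-ene-1,1,4-tricarboxylate | CC(C)(C)OC(=O)C(C/C(C)=C/C(=O)OC)C(=O)OC(C)(C)C
F3 | step 1 | 2-[(2E)-4-methoxy-2-methyl-4-oxobut-2-en-1-yl]propanedioic acid | OC(=O)C(C/C(C)=C/C(=O)OC)C(=O)O
F4 | step 1 | (4E)-6-methoxy-4-methyl-6-oxohex-4-enoic acid | OC(=O)CC/C(C)=C/C(=O)OC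
F5 | step 1 | methyl (2E)-6-chloro-3-methyl-6-oxohex-2-enoate | ClC(=O)CC/C(C)=C/C(=O)OC
F6 | step 1 | lithium enolate of ethyl 2-methylpropanoate | CCOC(O[Li])=C(C)C
F7 | step 11 | (1R,4aS,8aR)-6,6-ethylenedioxy-5,5,8a-trimethyl-2-methylidene-1,2,4a,5,6,7,8,8a-octahydronaphthalene-1-carboxylic acid | C=C1C=C[C@@H]2C(C)(C)C3(OCCO3)CC[C@@]2(C)[C@@H]1C(=O)O
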